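**One-step world.** In a one-step world a fixed share of the charge ends as target, so the plateau percentage stays put when the recipe changes. The south and south-west runs refuse this: their last two readings average 32.0 % and 22.9 %.

| flask | starting material | other conformer | remark | time |
|---|---|---|---|---|
| south | 0.050 M | 0.032 M | run made earlier |  |
| south-west | 0.050 M | 0.094 M | run made earlier |  |
| Saturday's | 0.050 M | 0.0250 M |  | 12 h |
| Monday's | 0.050 M | 0.0620 M |  | 12 h |

| run | time / h | target / % | starting material / % |
|---|---|---|---|
| south | 0.500 | 20.0 | 28.9 |
| south | 0.833 | 25.3 | 16.8 |
| south | 1.50 | 31.4 | 6.9 |
| south | 3.00 | 32.9 | 0 |
| south | 6.00 | 31.2 | 0 |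
| south-west | 0.500 | 13.4 | 23.0 |
| south-west | 0.833 | 19.5 | 15.0 |
| south-west | 1.50 | 21.9 | 6.0 |
| south-west | 3.00 | 22.6 | 1.0 |
| south-west | 6.00 | 23.3 | 1.4 |

(scatter of a reading: 1 percentage point)



1. which of the two there is more of at the end, Saturday's (target / isomer of the product)
2. which of the two there is more of at the end, Monday's (target / isomer of the product)
3. how much target is there at the end, in percent of the starting material and other conformer together charged: Saturday's
4. how much target is there at the end, in percent of the starting material and other conformer together charged: Monday's

**Freezing a slope.** Percentages hide the concentrations, so we convert: c(target) reads 0.0263 M in the south run and 0.0330 M in the south-west run. Between them c(starting material) is held, so we freeze the ratio of the gain in c(target) to the gain in c(other conformer), s = 0.109, the marginal yield. Run back along this line, the starting material's share is 0.0228 M of target.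

**Bench rule.** We add s times c(other conformer) to that share and take the plateau as lasting to the asked time. This gives 34.0 % target on Saturday's and 26.4 % on Monday's. The isomer was never read, so we guess that the remaining fraction 0.891 of the other conformer becomes isomer, which gives 29.7 % and 49.3 %. We therefore expect more target than isomer on Saturday's and more isomer than target on Monday's.

**The border.** The line spans c(other conformer)/c(starting material) from 0.640 to 1.88. Monday's ratio, 1.24, lies inside, but Saturday's, 0.500, is smaller than the span's lower end, so Saturday's figure is an extrapolation.

**Forecast, flask.** The forecast named isomer of the product on Saturday's and isomer of the product on Monday's, with 33.5 % and 26 % target, holding that “the other conformer goes mostly to the isomer”. Saturday's flask gives 35.5 % target and 27.5 % isomer; Monday's gives 27.3 % and 37.2 %.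

    2 starting material → self-condensation product (k = 0.0890 /M/min)
    other conformer → isomer of the product (k = 0.0190 /min)
    starting material + target → side product (k = 0.300 /M/min)
    starting material → target (k = 0.0180 /min)
    third conformer → third product (k = 0.0130 /min)
    starting material ⇌ other conformer (K = 0.480, k = 0.00740 /min)
    other conformer ⇌ third conformer (K = 3.00, k = 0.00200 /min)

**What s carries.** The rule fell short of Saturday's flask by 1.5 percentage points and of Monday's by 0.91 points. Monday's flask ends 8.2 points below Saturday's because it is charged with more other conformer: with Saturday's charge of other conformer it ends at 35.5 %, not 27.3 %. A neighbour of Saturday's flask charged with 0.0063 M other conformer has the ratio 0.126; the same s gives it 41.7 %, and it ends at 43.1 %.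

(The readings come from a simulation on assumed constants; noise was put on by code.)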